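**Retrosynthetic overview**

1. Numbering: unit 1 is the 5,7-dihydroxyflavanone (O1 to C8a, ring B C1' to C6'); unit 2 is the 5-hydroxy-7-methoxyflavanone (O1'' to C8a'', pendant ring C1''' to C6'''); the units are joined C3'–C8''.
2. Feature: ring B has O4'–H para to C1' and the unit 2 aryl on C3', ortho to that oxygen. That is the pattern left when a 4-aryl-1-methoxy-3-silyloxybutadiene adds to methyl propiolate and loses methanol, so ring B is built onto C8'' (bonds C2'–C3' and C1'–C6') and no biaryl coupling is needed.
3. End game: five benzyl ethers off ⇐ double asymmetric oxa-Michael closure of both pyranone rings (O1–C2, O1''–C2'') ⇐ bis-chalcone from two sequential Claisen–Schmidt condensations (C4a''-acetyl with 4-benzyloxybenzaldehyde, then C1'-CHO with a protected phloroacetophenone).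
4. The unit 2 ring stays symmetric (two MOM ethers flanking C8'', benzyl on the future O5'') until after the cycloaddition. One acetylation then defines C4a'', hydrogen bonding distinguishes O8a'' from O7'' for methylation, and the O5'' benzyl lets the ring close only through O8a''.
5. Ring order: unit 2 ring A (from phloroglucinol) → ring B (step 9) → both heterocycles together (step 19).

Key step: step 9

Assumption: the C3'–C8'' axis (three ortho oxygen substituents, one ortho hydrogen) is taken to rotate freely at room temperature, so it needs no descriptor, as in the target SMILES.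
Assumption: the thiourea pseudoenantiomer (quinidine- or quinine-derived) is taken to be the one that gives the (S) sense at C2 and C2''; it is to be identified by a trial on a model chalcone.

**Route**

Step 1
Reactants: 1 phloroglucinol
Product: 2 5-(benzyloxy)benzene-1,3-diol
Conditions: BnBr (1 equiv), 1 (3 equiv), K2CO3, DMF, 0 °C → rt
Reagents that add atoms: benzyl bromide, BrCc1ccccc1
Why: Williamson etherification with the symmetric triol in excess should stop mainly at the monoether, which is separated from recovered 1 and from the dibenzyl ether by extraction and chromatography.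

Step 2
Reactants: 2 5-(benzyloxy)benzene-1,3-diol
Product: 3 1-(benzyloxy)-3,5-bis(methoxymethoxy)benzene
Conditions: NaH (2.4 equiv), MOMCl (2.4 equiv), DMF, 0 °C → rt
Reagents that add atoms: chloromethyl methyl ether, COCCl
Why: O-alkylation of both phenoxides by the reactive chloromethyl ether (Williamson type) should be clean, and the benzyl ether is inert.

Step 3
Reactants: 3 1-(benzyloxy)-3,5-bis(methoxymethoxy)benzene
Product: 5 2-[4-(benzyloxy)-2,6-bis(methoxymethoxy)phenyl]ethanol, via aryllithium 4 (not isolated)
Conditions: n-BuLi (1.2 equiv), THF, 0 °C → rt; ethylene oxide (THF solution), 0 °C → rt; aq NH4Cl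
Reagents that add atoms: ethylene oxide, C1CO1
Why: Directed ortho-metalation takes place at the position between the two MOM groups, which is activated by double chelation, and the aryllithium opens ethylene oxide by SN2 to add the two-carbon arm at the future C8''.

Step 4
Reactants: 5 2-[4-(benzyloxy)-2,6-bis(methoxymethoxy)phenyl]ethanol
Product: 6 2-[4-(benzyloxy)-2,6-bis(methoxymethoxy)phenyl]acetaldehyde
Conditions: Dess–Martin periodinane, pyridine, CH2Cl2, 0 °C → rt; used at once
Reagents that add atoms: none
Why: Dess–Martin oxidation is near neutral and stops at the aldehyde, and the aryl acetaldehyde is carried on directly to limit enolization and self-aldol.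

Step 5
Reactants: 6 2-[4-(benzyloxy)-2,6-bis(methoxymethoxy)phenyl]acetaldehyde
Product: 7 rac-1-[4-(benzyloxy)-2,6-bis(methoxymethoxy)phenyl]but-3-yn-2-ol
Conditions: HC≡CMgBr (1.5 equiv), THF, −78 → 0 °C; aq NH4Cl
Reagents that add atoms: ethynylmagnesium bromide, C#C[Mg]Br
Why: Grignard 1,2-addition to the aldehyde gives the propargylic alcohol, and its carbinol centre is racemic and without consequence because step 6 removes it.

Step 6
Reactants: 7 rac-1-[4-(benzyloxy)-2,6-bis(methoxymethoxy)phenyl]but-3-yn-2-ol
Product: 8 1-[4-(benzyloxy)-2,6-bis(methoxymethoxy)phenyl]but-3-yn-2-one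
Conditions: Dess–Martin periodinane, pyridine, CH2Cl2, 0 °C; used crude
Reagents that add atoms: none
Why: Dess–Martin oxidation of a propargylic alcohol to the ynone is fast under buffered conditions that leave the acetals and the benzyl ether untouched.

Step 7
Reactants: 8 1-[4-(benzyloxy)-2,6-bis(methoxymethoxy)phenyl]but-3-yn-2-one
Product: 9 (E)-1-[4-(benzyloxy)-2,6-bis(methoxymethoxy)phenyl]-4-methoxybut-3-en-2-one
Conditions: MeOH (3 equiv), DABCO (10 mol %), CH2Cl2, 0 °C → rt
Reagents that add atoms: methanol, CO
Why: Amine-catalysed conjugate (oxa-Michael) addition of methanol to the terminal ynone should give the more stable (E)-β-methoxy enone, and the weak base does not enolize the benzylic CH2.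

Step 8
Reactants: 9 (E)-1-[4-(benzyloxy)-2,6-bis(methoxymethoxy)phenyl]-4-methoxybut-3-en-2-one
Product: 11 (1E,3Z)-4-[4-(benzyloxy)-2,6-bis(methoxymethoxy)phenyl]-1-methoxy-3-(trimethylsilyloxy)buta-1,3-diene, via lithium dienolate 10 (not isolated)
Conditions: LiN(SiMe3)2 (1.1 equiv), THF, −78 °C; Me3SiCl, Et3N, −78 → 0 °C; filtered under argon and used crude
Reagents that add atoms: chlorotrimethylsilane, C[Si](C)(C)Cl
Why: Kinetic enolization with silyl trapping can only occur at the benzylic CH2, and the (Z)-enolate (aryl cis to oxygen) is favoured because it avoids allylic strain between the aryl group and the methoxyvinyl arm; base-only conditions are chosen because silyl triflates or iodides would attack the MOM ethers.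

Step 9
Reactants: 11 (1E,3Z)-4-[4-(benzyloxy)-2,6-bis(methoxymethoxy)phenyl]-1-methoxy-3-(trimethylsilyloxy)buta-1,3-diene; 12 methyl propiolate
Product: 15 methyl 3-[4-(benzyloxy)-2,6-bis(methoxymethoxy)phenyl]-4-hydroxybenzoate, via cyclohexadiene cycloadduct 13 (not isolated), via aryl silyl ether 14 (not isolated)
Conditions: 12 (3 equiv), toluene, 110 °C, sealed tube; then K2CO3 (cat.), MeOH, rt
Reagents that add atoms: none
Why: The electron-rich diene 11 and the electron-poor alkyne 12 should combine in a concerted but strongly asynchronous normal-demand (4+2) cycloaddition, the closest known reaction being the addition of 1-methoxy-3-silyloxybutadienes to alkynyl esters with aromatization to 4-hydroxybenzoates. Ring B is closed by this intermolecular cycloaddition, which forms C2'–C3' and C1'–C6' in one operation; the cyclohexa-1,4-diene 13 then loses methanol across C6' and C3' to give the aromatic silyl ether 14, which basic methanol cleaves to phenol 15, and any 13 that survives heating is aromatized in the same treatment by desilylation and β-elimination of methoxide. No stereocentre is kept, because both sp3 carbons of 13 become aromatic. The step needs regioselectivity: both donors (OMe on C6', OSiMe3 on C4') place the largest HOMO coefficient on the aryl-bearing terminus C3', which bonds to the unsubstituted alkyne carbon (largest LUMO coefficient and the smallest partner), so the ester ends para to the phenol and the aryl group ortho to it. The (3Z) enol silane holds the bulky aryl group on the outside of the s-cis diene, and the twofold symmetry of the 2,6-bis(methoxymethoxy)aryl ring means its twist about the future C3'–C8'' bond creates no isomers.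

Step 10
Reactants: 15 methyl 3-[4-(benzyloxy)-2,6-bis(methoxymethoxy)phenyl]-4-hydroxybenzoate
Product: 16 methyl 4-(benzyloxy)-3-[4-(benzyloxy)-2,6-bis(methoxymethoxy)phenyl]benzoate
Conditions: BnBr, K2CO3, DMF, 50 °C
Reagents that add atoms: benzyl bromide, BrCc1ccccc1
Why: Williamson etherification of the phenol, made acidic by the para ester, protects O4' in a form that survives organolithium, hydroxide and acid and leaves in the final hydrogenolysis.

Step 11
Reactants: 16 methyl 4-(benzyloxy)-3-[4-(benzyloxy)-2,6-bis(methoxymethoxy)phenyl]benzoate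
Product: 17 {4-(benzyloxy)-3-[4-(benzyloxy)-2,6-bis(methoxymethoxy)phenyl]phenyl}methanol
Conditions: i-Bu2AlH (2.5 equiv), CH2Cl2, −78 → 0 °C; aq potassium sodium tartrate
Reagents that add atoms: none
Why: Hydride reduction of the aryl ester with i-Bu2AlH gives the benzylic alcohol, an oxidation level at C1' that tolerates the organolithium and hydroxide steps that follow.

Step 12
Reactants: 17 {4-(benzyloxy)-3-[4-(benzyloxy)-2,6-bis(methoxymethoxy)phenyl]phenyl}methanol
Product: 19 1-[6-(benzyloxy)-3-[2-(benzyloxy)-5-(hydroxymethyl)phenyl]-2,4-bis(methoxymethoxy)phenyl]ethan-1-one, via dilithio species 18 (not isolated)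
Conditions: n-BuLi (2.3 equiv), THF, 0 °C; MeC(O)N(OMe)Me (1.5 equiv), −78 °C → rt; aq NH4Cl
Reagents that add atoms: N-methoxy-N-methylacetamide, CC(=O)N(C)OC
Why: After the alkoxide has formed, directed ortho-metalation occurs at one of the two equivalent positions flanked by OMOM and OBn on the still symmetric unit 2 ring (the only sites between two oxygens), and Weinreb ketone synthesis with the amide gives the C4a'' acetyl group without over-addition.

Step 13
Reactants: 19 1-[6-(benzyloxy)-3-[2-(benzyloxy)-5-(hydroxymethyl)phenyl]-2,4-bis(methoxymethoxy)phenyl]ethan-1-one; 20 4-(benzyloxy)benzaldehyde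
Product: 21 (E)-1-[6-(benzyloxy)-3-[2-(benzyloxy)-5-(hydroxymethyl)phenyl]-2,4-bis(methoxymethoxy)phenyl]-3-[4-(benzyloxy)phenyl]prop-2-en-1-one
Conditions: 20 (1.3 equiv), KOH (50 % aq), EtOH, rt
Reagents that add atoms: none
Why: Claisen–Schmidt condensation of the only enolizable ketone with the non-enolizable aldehyde gives the (E)-enone by E1cB dehydration, and it is run while C1' is still an alcohol so that the molecule cannot condense with itself.

Step 14
Reactants: 21 (E)-1-[6-(benzyloxy)-3-[2-(benzyloxy)-5-(hydroxymethyl)phenyl]-2,4-bis(methoxymethoxy)phenyl]-3-[4-(benzyloxy)phenyl]prop-2-en-1-one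
Product: 22 4-(benzyloxy)-3-[4-(benzyloxy)-3-[(E)-3-[4-(benzyloxy)phenyl]prop-2-enoyl]-2,6-bis(methoxymethoxy)phenyl]benzaldehyde
Conditions: MnO2 (activated, excess), CH2Cl2, rt
Reagents that add atoms: none
Why: MnO2 oxidizes the electron-rich benzylic alcohol selectively to the aldehyde and leaves the enone, the acetals and the benzyl ethers alone.

Step 15
Reactants: 23 2',4',6'-trihydroxyacetophenone
Product: 24 1-[2,4-bis(benzyloxy)-6-hydroxyphenyl]ethan-1-one
Conditions: BnBr (2.1 equiv), K2CO3, acetone, reflux
Reagents that add atoms: benzyl bromide, BrCc1ccccc1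
Why: Williamson etherification takes the two free hydroxyls, while the hydroxyl hydrogen-bonded to the acetyl group is much less nucleophilic and stays free as the future O1.

Step 16
Reactants: 22 4-(benzyloxy)-3-[4-(benzyloxy)-3-[(E)-3-[4-(benzyloxy)phenyl]prop-2-enoyl]-2,6-bis(methoxymethoxy)phenyl]benzaldehyde; 24 1-[2,4-bis(benzyloxy)-6-hydroxyphenyl]ethan-1-one
Product: 25 bis-chalcone with unit 2 ring as bis-MOM ether: (E)-3-[4-(benzyloxy)-3-[4-(benzyloxy)-3-[(E)-3-[4-(benzyloxy)phenyl]prop-2-enoyl]-2,6-bis(methoxymethoxy)phenyl]phenyl]-1-[2,4-bis(benzyloxy)-6-hydroxyphenyl]prop-2-en-1-one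
Conditions: 24 (1.2 equiv), KOH, EtOH–THF, rt
Reagents that add atoms: none
Why: A second Claisen–Schmidt condensation joins the enolate of 24 to the aldehyde, the enone already present has no enolizable hydrogen, and the strongly basic medium keeps the new 2'-hydroxychalcone open as its phenoxide.

Step 17
Reactants: 25 bis-chalcone with unit 2 ring as bis-MOM ether
Product: 26 bis-chalcone with free O7''–H and O8a''–H (unit 2 ring) and free O1–H precursor hydroxyl (unit 1 ring A)
Conditions: HCl (conc., 5 % v/v), MeOH–THF, rt
Reagents that add atoms: none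
Why: Acid-catalysed acetal exchange with methanol removes both MOM groups at room temperature, where benzyl ethers and enones are stable and acid-promoted ring closure of 2'-hydroxy-6'-alkoxychalcones is slow.

Step 18
Reactants: 26 bis-chalcone triol
Product: 27 bis-chalcone with O7''-methyl ether
Conditions: MeI (1.2 equiv), K2CO3 (1.2 equiv), acetone, rt
Reagents that add atoms: iodomethane, CI
Why: Of the three phenols only O7''–H, para to the carbonyl, is not hydrogen-bonded, so it is the most acidic and is the one methylated in this Williamson etherification with one equivalent of base.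

Step 19
Reactants: 27 bis-chalcone with O7''-methyl ether
Product: 28 (2S,2''S)-penta-O-benzyl biflavanone (benzyl on O5, O7, O4', O5'', O4''')
Conditions: 3,5-bis(trifluoromethyl)phenyl thiourea derived from 9-amino-9-deoxy-epi-quinidine or 9-amino-9-deoxy-epi-quinine (20 mol %, pseudoenantiomer that gives 2S,2''S), toluene, rt
Reagents that add atoms: none
Why: Two independent catalyst-controlled intramolecular oxa-Michael additions (6-endo-trig, O1 to C2 and O1'' to C2'') of the 2'-hydroxychalcone units should set both stereocentres as (S), the thiourea binding each carbonyl while the quinuclidine delivers the phenol to one enone face; regiochemistry is fixed because O5'' is benzylated and O7'' methylated, and two separate events deplete the (2R,2''R) enantiomer statistically.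

Step 20
Reactants: 28 (2S,2''S)-penta-O-benzyl biflavanone
Product: 29 target, (2S,2''S)-3',8''-biflavanone with 5,7,4',5'',4'''-pentahydroxy and 7''-methoxy groups
Conditions: H2 (1 atm), Pd/C (10 wt % Pd on carbon), EtOAc–MeOH, rt
Reagents that add atoms: none
Why: Hydrogenolysis cleaves the five benzyl ethers under neutral conditions, so C2 and C2'' cannot epimerize through base-induced ring opening, and the reaction is stopped at full debenzylation to spare the benzylic C2–O bonds and the ketones.

**Compound list**

1 | phloroglucinol | Oc1cc(O)cc(O)c1 | starting material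
2 | 5-(benzyloxy)benzene-1,3-diol | Oc1cc(O)cc(OCc2ccccc2)c1 | intermediate
3 | 1-(benzyloxy)-3,5-bis(methoxymethoxy)benzene | COCOc1cc(OCOC)cc(OCc2ccccc2)c1 | intermediate
4 | [4-(benzyloxy)-2,6-bis(methoxymethoxy)phenyl]lithium | [Li]c1c(OCOC)cc(OCc2ccccc2)cc1OCOC | intermediate (not isolated)
5 | 2-[4-(benzyloxy)-2,6-bis(methoxymethoxy)phenyl]ethanol | OCCc1c(OCOC)cc(OCc2ccccc2)cc1OCOC | intermediate
6 | 2-[4-(benzyloxy)-2,6-bis(methoxymethoxy)phenyl]acetaldehyde | O=CCc1c(OCOC)cc(OCc2ccccc2)cc1OCOC | intermediate
7 | rac-1-[4-(benzyloxy)-2,6-bis(methoxymethoxy)phenyl]but-3-yn-2-ol (racemic) | C#CC(O)Cc1c(OCOC)cc(OCc2ccccc2)cc1OCOC | intermediate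
8 | 1-[4-(benzyloxy)-2,6-bis(methoxymethoxy)phenyl]but-3-yn-2-one | C#CC(=O)Cc1c(OCOC)cc(OCc2ccccc2)cc1OCOC | intermediate
9 | (E)-1-[4-(benzyloxy)-2,6-bis(methoxymethoxy)phenyl]-4-methoxybut-3-en-2-one | CO/C=C/C(=O)Cc1c(OCOC)cc(OCc2ccccc2)cc1OCOC | intermediate
10 | lithium (1Z,3E)-dienolate of 9 | CO/C=C/C(O[Li])=C/c1c(OCOC)cc(OCc2ccccc2)cc1OCOC | intermediate (not isolated)
11 | (1E,3Z)-4-[4-(benzyloxy)-2,6-bis(methoxymethoxy)phenyl]-1-methoxy-3-(trimethylsilyloxy)buta-1,3-diene | CO/C=C/C(O[Si](C)(C)C)=C/c1c(OCOC)cc(OCc2ccccc2)cc1OCOC | intermediate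
12 | methyl propiolate | C#CC(=O)OC | starting material
13 | methyl 3-[4-(benzyloxy)-2,6-bis(methoxymethoxy)phenyl]-6-methoxy-4-(trimethylsilyloxy)cyclohexa-1,4-diene-1-carboxylate (racemic mixture of diastereomers) | COC(=O)C1=CC(c2c(OCOC)cc(OCc3ccccc3)cc2OCOC)C(O[Si](C)(C)C)=CC1OC | intermediate (not isolated)
14 | methyl 3-[4-(benzyloxy)-2,6-bis(methoxymethoxy)phenyl]-4-(trimethylsilyloxy)benzoate | COC(=O)c1ccc(O[Si](C)(C)C)c(-c2c(OCOC)cc(OCc3ccccc3)cc2OCOC)c1 | intermediate (not isolated)
15 | methyl 3-[4-(benzyloxy)-2,6-bis(methoxymethoxy)phenyl]-4-hydroxybenzoate | COC(=O)c1ccc(O)c(-c2c(OCOC)cc(OCc3ccccc3)cc2OCOC)c1 | intermediate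
16 | methyl 4-(benzyloxy)-3-[4-(benzyloxy)-2,6-bis(methoxymethoxy)phenyl]benzoate | COC(=O)c1ccc(OCc2ccccc2)c(-c2c(OCOC)cc(OCc3ccccc3)cc2OCOC)c1 | intermediate
17 | {4-(benzyloxy)-3-[4-(benzyloxy)-2,6-bis(methoxymethoxy)phenyl]phenyl}methanol | OCc1ccc(OCc2ccccc2)c(-c2c(OCOC)cc(OCc3ccccc3)cc2OCOC)c1 | intermediate
18 | dilithio species of 17 (lithium alkoxide, aryllithium between OMOM and OBn) | [Li]OCc1ccc(OCc2ccccc2)c(-c2c(OCOC)cc(OCc3ccccc3)c([Li])c2OCOC)c1 | intermediate (not isolated)
19 | 1-[6-(benzyloxy)-3-[2-(benzyloxy)-5-(hydroxymethyl)phenyl]-2,4-bis(methoxymethoxy)phenyl]ethan-1-one | CC(=O)c1c(OCc2ccccc2)cc(OCOC)c(-c2cc(CO)ccc2OCc2ccccc2)c1OCOC | intermediate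
20 | 4-(benzyloxy)benzaldehyde | O=Cc1ccc(OCc2ccccc2)cc1 | starting material
21 | (E)-1-[6-(benzyloxy)-3-[2-(benzyloxy)-5-(hydroxymethyl)phenyl]-2,4-bis(methoxymethoxy)phenyl]-3-[4-(benzyloxy)phenyl]prop-2-en-1-one | O=C(/C=C/c1ccc(OCc2ccccc2)cc1)c1c(OCc2ccccc2)cc(OCOC)c(-c2cc(CO)ccc2OCc2ccccc2)c1OCOC | intermediate
22 | 4-(benzyloxy)-3-[4-(benzyloxy)-3-[(E)-3-[4-(benzyloxy)phenyl]prop-2-enoyl]-2,6-bis(methoxymethoxy)phenyl]benzaldehyde | O=C(/C=C/c1ccc(OCc2ccccc2)cc1)c1c(OCc2ccccc2)cc(OCOC)c(-c2cc(C=O)ccc2OCc2ccccc2)c1OCOC | intermediate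
23 | 2',4',6'-trihydroxyacetophenone | CC(=O)c1c(O)cc(O)cc1O | starting material
24 | 1-[2,4-bis(benzyloxy)-6-hydroxyphenyl]ethan-1-one | CC(=O)c1c(O)cc(OCc2ccccc2)cc1OCc1ccccc1 | intermediate
25 | bis-chalcone, unit 2 ring as bis-MOM ether, both enones (E) | O=C(/C=C/c1ccc(OCc2ccccc2)cc1)c1c(OCc2ccccc2)cc(OCOC)c(-c2cc(/C=C/C(=O)c3c(O)cc(OCc4ccccc4)cc3OCc3ccccc3)ccc2OCc2ccccc2)c1OCOC | intermediate
26 | bis-chalcone triol (free O7''–H, O8a''–H and unit 1 ring A 2'-OH), both enones (E) | O=C(/C=C/c1ccc(OCc2ccccc2)cc1)c1c(OCc2ccccc2)cc(O)c(-c2cc(/C=C/C(=O)c3c(O)cc(OCc4ccccc4)cc3OCc3ccccc3)ccc2OCc2ccccc2)c1O | intermediate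
27 | bis-chalcone O7''-methyl ether, both enones (E) | O=C(/C=C/c1ccc(OCc2ccccc2)cc1)c1c(OCc2ccccc2)cc(OC)c(-c2cc(/C=C/C(=O)c3c(O)cc(OCc4ccccc4)cc3OCc3ccccc3)ccc2OCc2ccccc2)c1O | intermediate
28 | (2S,2''S)-5,7,4',5'',4'''-penta-O-benzyl-7''-O-methyl-3',8''-biflavanone | COc1cc(OCc2ccccc2)c2c(c1-c1cc([C@@H]3CC(=O)c4c(OCc5ccccc5)cc(OCc5ccccc5)cc4O3)ccc1OCc1ccccc1)O[C@H](c1ccc(OCc3ccccc3)cc1)CC2=O | intermediate
29 | target, (2S,2''S)-5,7,4',5'',4'''-pentahydroxy-7''-methoxy-3',8''-biflavanone | COc1cc(O)c2c(c1-c1cc([C@@H]3CC(=O)c4c(O)cc(O)cc4O3)ccc1O)O[C@H](c1ccc(O)cc1)CC2=O | target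

**Step count**

Total: 20 steps. Longest linear sequence: 19 steps (steps 1 to 14 and 16 to 20; step 15 is a one-step branch).

**Three steps most likely to fail**

Step 9. The twisted aryl ring places its two ortho acetal groups over both faces of the diene terminus C3'. Bond formation there may become so slow that hydrolytic loss of the enol silane, polymerization of the propiolate, or an open-chain Michael-type adduct that does not close takes over. The fallback gives up ring construction for a direct biaryl coupling; it sets out from 3 and comes back to the route at 16. Compound 3 is lithiated as in step 3 to aryllithium 4 and transmetalated with ZnCl2 to [4-(benzyloxy)-2,6-bis(methoxymethoxy)phenyl]zinc chloride F1. This is coupled (Negishi reaction; Pd2(dba)3, SPhos, THF, 60 °C) with methyl 4-(benzyloxy)-3-iodobenzoate F2, which is made from commercial methyl 4-hydroxy-3-iodobenzoate with BnBr and K2CO3. The product is 16, and steps 3 to 10 are bypassed.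

Step 19. Facial selectivity in one or both closures may be low, and it may be eroded further by reversible ring opening of the flavanones or by uncatalysed background cyclization of the 6'-alkoxy chalcone of unit 2. The fallback replaces catalyst control by separation; it sets out from 27 and comes back at 28. Compound 27 is cyclized without stereocontrol (NaOAc, EtOH, reflux) to the mixture of the four stereoisomers of the penta-O-benzyl biflavanone F5. The (2S,2''S) isomer 28 is then isolated by preparative HPLC on a polysaccharide chiral stationary phase, and its configuration is assigned by electronic circular dichroism against (2S)-naringenin. The unwanted isomers can be returned to the NaOAc equilibration.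

Step 12. Lithiation may be incomplete or misdirected (deprotonation of a benzylic OCH2 with Wittig rearrangement, or metalation on ring B next to O4'), and the hindered aryllithium may be quenched by proton transfer from the acetamide instead of adding to it. The fallback replaces deprotonation by electrophilic substitution and cross-coupling; it sets out from 17 and comes back at 19. NBS (1.0 equiv, MeCN, 0 °C) should brominate only the trioxygenated unit 2 ring, at one of its two equivalent free positions, to give the aryl bromide F3. Stille coupling with tributyl(1-ethoxyvinyl)stannane (Pd(PPh3)4, toluene, 100 °C) gives the 1-ethoxyvinyl arene F4. Brief hydrolysis with dilute aqueous oxalic acid in THF then gives 19 with the MOM ethers intact.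

**Further compounds**

F1 | step 9 | [4-(benzyloxy)-2,6-bis(methoxymethoxy)phenyl]zinc chloride | Cl[Zn]c1c(OCOC)cc(OCc2ccccc2)cc1OCOC
F2 | step 9 | methyl 4-(benzyloxy)-3-iodobenzoate | COC(=O)c1ccc(OCc2ccccc2)c(I)c1
F3 | step 12 | {4-(benzyloxy)-3-[4-(benzyloxy)-3-bromo-2,6-bis(methoxymethoxy)phenyl]phenyl}methanol | OCc1ccc(OCc2ccccc2)c(-c2c(OCOC)cc(OCc3ccccc3)c(Br)c2OCOC)c1
F4 | step 12 | {4-(benzyloxy)-3-[4-(benzyloxy)-3-(1-ethoxyvinyl)-2,6-bis(methoxymethoxy)phenyl]phenyl}methanol | C=C(OCC)c1c(OCc2ccccc2)cc(OCOC)c(-c2cc(CO)ccc2OCc2ccccc2)c1OCOC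
F5 | step 19 | 5,7,4',5'',4'''-penta-O-benzyl-7''-O-methyl-3',8''-biflavanone, mixture of the four C2/C2'' stereoisomers | COc1cc(OCc2ccccc2)c2c(c1-c1cc(C3CC(=O)c4c(OCc5ccccc5)cc(OCc5ccccc5)cc4O3)ccc1OCc1ccccc1)OC(c1ccc(OCc3ccccc3)cc1)CC2=O
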